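I had no rate constants for the alder flask, so I asked what its end state had to be and what a further charge could buy.

| setting | alder | maple | flask |
|---|---|---|---|
| substrate | 0.0050 M | 0.0050 M | 0.0050 M |
| partner | 0.60 equiv | 0.60 equiv | 0.600 equiv |
| capture agent | 1.5 mM | 3 mM | 1.50 mM |
| remark | the very flask that is asked about, followed so far | run made earlier |  |
| time |  |  | 20 min |

| run | time / min | target / % |
|---|---|---|
| alder | 1.00 | 17.7 |
| alder | 1.33 | 20.0 |
| alder | 2.00 | 22.1 |
| alder | 3.00 | 22.1 |
| alder | 5.00 | 22.9 |
| alder | 8.00 | 21.6 |
| alder | 12.0 | 21.6 |
| maple | 0.200 | 3.7 |
| maple | 0.667 | 13.5 |
| maple | 1.00 | 17.5 |
| maple | 1.50 | 18.6 |
| maple | 2.50 | 20.4 |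
| maple | 3.00 | 21.1 |
| maple | 4.00 | 20.3 |

(each reading ± 0.5 percentage points)

- percent here means substrate units held: one side product counts as two
- what is taken out of target is counted as made
- what was read earlier has a scatter of 0.5 percentage points, one standard deviation
- steps thought possible: substrate + partner -> open intermediate; open intermediate -> target; open intermediate + capture agent -> trapped intermediate; substrate + open intermediate -> side product; 2 partner -> self-condensation product
- additions bring no volume worth counting

- north-west: at 20 min take out 90% of the target then present, then wait 20 min
- north: change nothing and wait 20 min more
- north-east: at 20 min add partner, 50.0% of the amount charged, then wait 20 min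
- south: at 20 min add substrate, 50.0% of the amount charged, then wait 20 min

- target, in percent of the substrate first charged, at 20 min
- what to do for the largest gain in target; "none" if nothing gains more than 2 percentage points (north-west / north / north-east / south / none)
- target present, with what was taken out counted in, in percent of the substrate first charged, after north-east
- target present, with what was taken out counted in, in percent of the substrate first charged, after south

In the alder flask, the target readings stopped rising by 2.00 min. The readings from there to 12.0 min averaged 22.1%, with a scatter of 0.5 percentage points on each. So I put target at 20 min at that value and expected nothing from waiting. The maple flask, with 3 mM of capture agent, read 21.1% at 3.00 min, which stood 1.00 point below that average.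

I looked at the charges instead. In the alder flask c(partner) was charged at 3.00 mM, smaller than the 0.0050 M of c(substrate), and I took partner as the limiting reagent, as a working guess. So I counted target against partner in the alder flask. Target per unit of partner charged read 0.368, and I called this the partner return.

The decision followed from it. North-east adds 0.300 equiv of partner, so at the same return I expected a gain of 11 points, which makes 33.1%. This assumed that the new partner would find substrate, and target readings do not show how much substrate stood. South adds no partner, so my rule gave it no gain. No listed step consumes target, so I expected nothing from north-west. I would charge partner.

The forecast also chose north-east, with 22% at 20 min and 22% after south. But it gave 25.5% after north-east, on the ground that “North-east converts the leftover substrate, now with little side reaction”. My figure stood higher than that by 7.6 points.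

The alder flask gave 21.7% at 20 min, 21.7% after south and 34.8% after north-east.

    substrate + partner → open intermediate (k = 15.0 M⁻¹ s⁻¹)
    open intermediate → target (k = 0.0280 s⁻¹)
    open intermediate + capture agent → trapped intermediate (k = 1.70 M⁻¹ s⁻¹)
    substrate + open intermediate → side product (k = 6.00 M⁻¹ s⁻¹)
    2 partner → self-condensation product (k = 14.0 M⁻¹ s⁻¹)

At 20.0 min the alder flask held 47.6% of its substrate and 0% of its partner free. The added partner returned 0.438, more than the 0.368 of the first charge. For the neighbour charged with 0.150 equiv of partner, its other charges held, the partner return reckoned 5.52%, and at 20.0 min that neighbour held 6.51% of target.

The earlier runs and the new flask are calculated from invented constants; the scatter is artificial.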